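The plan rests on cutting the hexasubstituted benzene ring of the benzofuran-2(3H)-one core into a squaric ester and a furan. C4, C5, C6 and C7, with O4, O6, O7 and the C5 acyl carbon, map onto the four carbons of a cyclobutenone; the C7a–C3a edge with O1 and C2 is the C5–C4 bond of 2-methoxyfuran, whose C2 is already at the lactone oxidation level. Heating a 4-furyl-4-(methoxymethoxy)cyclobutenone bearing an isopropoxy group and a dithiane-masked 3-phenylpropanoyl group forms C4–C3a and the whole benzene ring in one operation, leaving O4 as the only free hydroxyl for methylation.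

Key step: step 4

Remark on the chemistry: the carbinol carbon of the cyclobutenone precursor is formed without control and is erased in the key step, so that compound is a racemate and is drawn without a stereodescriptor. The only stereo-element of the target is the Z benzylidene double bond, set in step 7. All starting materials are assumed to be catalogue compounds.

Step 1
Reactants: 1 3-phenylpropanal; 2 propane-1,3-dithiol
Product: 3 2-(2-phenylethyl)-1,3-dithiane
Conditions: BF3·OEt2, CH2Cl2, 0 °C → rt
Reagents that add atoms: none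
Why: Lewis-acid-catalysed dithioacetalisation of an unhindered aliphatic aldehyde should give the acyl-anion precursor for the C5 side chain without complication.

Step 2
Reactants: 3 2-(2-phenylethyl)-1,3-dithiane; 4 diisopropyl squarate
Product: 8 3-isopropoxy-4-[2-(2-phenylethyl)-1,3-dithian-2-yl]cyclobut-3-ene-1,2-dione, via lithiodithiane 5 (not isolated), via lithium cyclobutenolate 6 (not isolated), via tertiary trifluoroacetate 7 (not isolated)
Conditions: n-BuLi, THF, −30 °C; 4, −78 °C; (CF3CO)2O, −78 °C; H2O/NaHCO3, 0 °C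
Reagents that add atoms: water, O
Why: Corey–Seebach deprotonation gives a dithianyl anion that adds 1,2 to a squarate carbonyl, and trifluoroacetylation of the alkoxide triggers ionisation, capture of water and loss of isopropanol to the cyclobutenedione (the standard squarate addition and acid rearrangement sequence), while a stray conjugate addition–elimination would converge on the same product.

Step 3
Reactants: 8 3-isopropoxy-4-[2-(2-phenylethyl)-1,3-dithian-2-yl]cyclobut-3-ene-1,2-dione; 9 2-methoxyfuran
Product: 12 (±)-3-isopropoxy-4-(5-methoxyfuran-2-yl)-4-(methoxymethoxy)-2-[2-(2-phenylethyl)-1,3-dithian-2-yl]cyclobut-2-en-1-one, via 5-lithio-2-methoxyfuran 10 (not isolated), via lithium carbinolate 11 (not isolated)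
Conditions: 9, n-BuLi, THF, −78 → 0 °C; 8, −78 °C; MOMCl, −78 → 0 °C; NaHCO3 (aq)
Reagents that add atoms: chloromethyl methyl ether, COCCl
Why: C5-lithiated 2-methoxyfuran should add 1,2 to the ketone-like carbonyl next to the isopropoxy-bearing carbon (the other carbonyl is a deactivated vinylogous ester shielded by the quaternary dithiane), and Williamson-type capping of the lithium alkoxide with MOMCl keeps a free hydroxyl out of the thermolysis; the new carbinol centre forms as a racemate and is destroyed in step 4.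

Step 4
Reactants: 12 (±)-3-isopropoxy-4-(5-methoxyfuran-2-yl)-4-(methoxymethoxy)-2-[2-(2-phenylethyl)-1,3-dithian-2-yl]cyclobut-2-en-1-one
Product: 15 6-isopropoxy-2-methoxy-7-(methoxymethoxy)-5-[2-(2-phenylethyl)-1,3-dithian-2-yl]benzofuran-4-ol, via dienylketene 13 (not isolated), via cyclohexadienone 14 (not isolated)
Conditions: PhMe (degassed, dilute), 110 °C, Ar
Reagents that add atoms: none
Why: Thermal conrotatory 4π opening of the cyclobutenone cleaves the bond between the carbonyl carbon and the carbinol carbon, the methoxymethoxy donor rotating outward, so that (Z)-dienylketene 13 has the furyl group turned toward the ketene. Disrotatory 6π electrocyclisation across the ketene C=C, the enol-ether C=C and the furan C=C next to the point of attachment joins the ketene carbon to the furan β-carbon (C4–C3a) and closes the benzene ring as dienone 14, which enolises to phenol 15. The closest known reaction type is the thermal ring expansion of 4-aryl- and 4-heteroaryl-4-oxycyclobutenones to hydroquinone monoethers (Moore rearrangement). No stereocentre is created: the racemic carbinol carbon becomes aromatic C7 and the transient C3a–H centre is lost on enolisation. The step needs torquoselectivity (oxygen outward, furyl inward), which the known outward preference of a donor alkoxy group secures, while regiochemistry is fixed because only one furan carbon lies next to the attachment point and the capped oxygen cannot trap the ketene. The ketene carbon becomes C4 and emerges as the only free hydroxyl, which dictates where the methyl ether is placed in the next step.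

Step 5
Reactants: 15 6-isopropoxy-2-methoxy-7-(methoxymethoxy)-5-[2-(2-phenylethyl)-1,3-dithian-2-yl]benzofuran-4-ol
Product: 16 6-isopropoxy-2,4-dimethoxy-7-(methoxymethoxy)-5-[2-(2-phenylethyl)-1,3-dithian-2-yl]benzofuran
Conditions: MeI, K2CO3, DMF, rt, Ar
Reagents that add atoms: iodomethane, CI
Why: Williamson O-methylation of the single free phenol should be far faster than S-alkylation of the thioacetal, and capping O4 before the lactone is unveiled rules out translactonisation between O1 and O4.

Step 6
Reactants: 16 6-isopropoxy-2,4-dimethoxy-7-(methoxymethoxy)-5-[2-(2-phenylethyl)-1,3-dithian-2-yl]benzofuran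
Product: 18 6-isopropoxy-4-methoxy-7-(methoxymethoxy)-5-[2-(2-phenylethyl)-1,3-dithian-2-yl]benzofuran-2(3H)-one, via oxocarbenium chloride 17 (not isolated)
Conditions: HCl (1.1 equiv, 4 M in dioxane), CH2Cl2, −20 °C → rt; NaHCO3 (aq)
Reagents that add atoms: none
Why: Protonation at C3 of the ketene-acetal-like 2-methoxybenzofuran gives dialkoxycarbenium chloride 17, which chloride demethylates by SN2 (the hydrogen halide cleavage of ketene acetals to ester and alkyl halide), so the lactone forms without water and cannot open to an arylacetic ester, and the single equivalent of acid is consumed before it can attack the MOM ether.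

Step 7
Reactants: 18 6-isopropoxy-4-methoxy-7-(methoxymethoxy)-5-[2-(2-phenylethyl)-1,3-dithian-2-yl]benzofuran-2(3H)-one; 19 benzaldehyde
Product: 21 (Z)-3-benzylidene-6-isopropoxy-4-methoxy-7-(methoxymethoxy)-5-[2-(2-phenylethyl)-1,3-dithian-2-yl]benzofuran-2(3H)-one, via aldol adduct 20 (not isolated)
Conditions: Et3N (cat.), PhMe, 4 Å MS, 80 °C, Ar
Reagents that add atoms: none
Why: Knoevenagel-type aldol condensation of the acidic lactone methylene (E1cB dehydration of aldol 20) uses a tertiary amine that cannot aminolyse the aryl lactone, the masked ketone cannot compete, and the Z geometry is expected under thermodynamic control because the phenyl group then lies beside the lactone carbonyl and away from the C4 methoxy group.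

Step 8
Reactants: 21 (Z)-3-benzylidene-6-isopropoxy-4-methoxy-7-(methoxymethoxy)-5-[2-(2-phenylethyl)-1,3-dithian-2-yl]benzofuran-2(3H)-one
Product: 22 (Z)-3-benzylidene-6-isopropoxy-4-methoxy-7-(methoxymethoxy)-5-(3-phenylpropanoyl)benzofuran-2(3H)-one
Conditions: Hg(ClO4)2·3H2O, CaCO3, THF/H2O, 0 °C
Reagents that add atoms: water, O
Why: Thiophilic divalent mercury ionises the thioacetal to a thionium ion that water hydrolyses (Corey–Seebach dithiane unmasking), a non-oxidative method chosen because the para-dialkoxy arene would not tolerate halogen- or iodine-based oxidants, and CaCO3 buffers the acid so that the MOM ether and the lactone should survive.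

Step 9
Reactants: 22 (Z)-3-benzylidene-6-isopropoxy-4-methoxy-7-(methoxymethoxy)-5-(3-phenylpropanoyl)benzofuran-2(3H)-one
Product: 24 (Z)-3-benzylidene-6,7-dihydroxy-4-methoxy-5-(3-phenylpropanoyl)benzofuran-2(3H)-one, via cyclic chloroborate 23 (not isolated)
Conditions: BCl3, CH2Cl2, −78 → −20 °C; H2O
Reagents that add atoms: none
Why: Lewis-acid dealkylation with BCl3 should cleave the secondary isopropyl ether and the MOM acetal at low temperature, the boron on O6 chelates the C5 ketone and so keeps the carbonyl from directing cleavage of the C4 methyl ether, and the air-sensitive catechol appears only in the last step with the alkene geometry untouched.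

Compound list
1 | 3-phenylpropanal | O=CCCc1ccccc1 | starting material
2 | propane-1,3-dithiol | SCCCS | starting material
3 | 2-(2-phenylethyl)-1,3-dithiane | C1CSC(CCc2ccccc2)SC1 | intermediate
4 | diisopropyl squarate | CC(C)OC1=C(OC(C)C)C(=O)C1=O | starting material
5 | 2-lithio-2-(2-phenylethyl)-1,3-dithiane | [Li]C1(CCc2ccccc2)SCCCS1 | intermediate
6 | lithium 2,3-diisopropoxy-4-oxo-1-[2-(2-phenylethyl)-1,3-dithian-2-yl]cyclobut-2-en-1-olate (racemic) | CC(C)OC1=C(OC(C)C)C([O-])(C2(CCc3ccccc3)SCCCS2)C1=O.[Li+] | intermediate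
7 | 2,3-diisopropoxy-4-oxo-1-[2-(2-phenylethyl)-1,3-dithian-2-yl]cyclobut-2-en-1-yl trifluoroacetate (racemic) | CC(C)OC1=C(OC(C)C)C(OC(=O)C(F)(F)F)(C2(CCc3ccccc3)SCCCS2)C1=O | intermediate
8 | 3-isopropoxy-4-[2-(2-phenylethyl)-1,3-dithian-2-yl]cyclobut-3-ene-1,2-dione | CC(C)OC1=C(C2(CCc3ccccc3)SCCCS2)C(=O)C1=O | intermediate
9 | 2-methoxyfuran | COc1ccco1 | starting material
10 | 5-lithio-2-methoxyfuran | [Li]c1ccc(OC)o1 | intermediate
11 | lithium 2-isopropoxy-1-(5-methoxyfuran-2-yl)-4-oxo-3-[2-(2-phenylethyl)-1,3-dithian-2-yl]cyclobut-2-en-1-olate (racemic) | CC(C)OC1=C(C2(CCc3ccccc3)SCCCS2)C(=O)C1([O-])c1ccc(OC)o1.[Li+] | intermediate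
12 | (±)-3-isopropoxy-4-(5-methoxyfuran-2-yl)-4-(methoxymethoxy)-2-[2-(2-phenylethyl)-1,3-dithian-2-yl]cyclobut-2-en-1-one | O=C1C(C2(CCc3ccccc3)SCCCS2)=C(OC(C)C)C1(OCOC)c1ccc(OC)o1 | intermediate
13 | (Z)-3-isopropoxy-4-(5-methoxyfuran-2-yl)-4-(methoxymethoxy)-2-[2-(2-phenylethyl)-1,3-dithian-2-yl]buta-1,3-dien-1-one (dienylketene) | O=C=C(C1(CCc2ccccc2)SCCCS1)/C(OC(C)C)=C(/OCOC)c1ccc(OC)o1 | intermediate
14 | 6-isopropoxy-2-methoxy-7-(methoxymethoxy)-5-[2-(2-phenylethyl)-1,3-dithian-2-yl]-3aH-benzofuran-4-one (racemic) | COC1=CC2C(=O)C(C3(CCc4ccccc4)SCCCS3)=C(OC(C)C)C(OCOC)=C2O1 | intermediate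
15 | 6-isopropoxy-2-methoxy-7-(methoxymethoxy)-5-[2-(2-phenylethyl)-1,3-dithian-2-yl]benzofuran-4-ol | COc1cc2c(O)c(C3(CCc4ccccc4)SCCCS3)c(OC(C)C)c(OCOC)c2o1 | intermediate
16 | 6-isopropoxy-2,4-dimethoxy-7-(methoxymethoxy)-5-[2-(2-phenylethyl)-1,3-dithian-2-yl]benzofuran | COc1cc2c(OC)c(C3(CCc4ccccc4)SCCCS3)c(OC(C)C)c(OCOC)c2o1 | intermediate
17 | 6-isopropoxy-2,4-dimethoxy-7-(methoxymethoxy)-5-[2-(2-phenylethyl)-1,3-dithian-2-yl]-3H-benzofuran-1-ium chloride | C[O+]=C1Cc2c(OC)c(C3(CCc4ccccc4)SCCCS3)c(OC(C)C)c(OCOC)c2O1.[Cl-] | intermediate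
18 | 6-isopropoxy-4-methoxy-7-(methoxymethoxy)-5-[2-(2-phenylethyl)-1,3-dithian-2-yl]benzofuran-2(3H)-one | O=C1Cc2c(OC)c(C3(CCc4ccccc4)SCCCS3)c(OC(C)C)c(OCOC)c2O1 | intermediate
19 | benzaldehyde | O=Cc1ccccc1 | starting material
20 | 3-[hydroxy(phenyl)methyl]-6-isopropoxy-4-methoxy-7-(methoxymethoxy)-5-[2-(2-phenylethyl)-1,3-dithian-2-yl]benzofuran-2(3H)-one (mixture of racemic diastereomers) | O=C1Oc2c(OCOC)c(OC(C)C)c(C3(CCc4ccccc4)SCCCS3)c(OC)c2C1C(O)c1ccccc1 | intermediate
21 | (Z)-3-benzylidene-6-isopropoxy-4-methoxy-7-(methoxymethoxy)-5-[2-(2-phenylethyl)-1,3-dithian-2-yl]benzofuran-2(3H)-one | COc1c(C2(CCc3ccccc3)SCCCS2)c(OC(C)C)c(OCOC)c2c1/C(=C/c1ccccc1)C(=O)O2 | intermediate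
22 | (Z)-3-benzylidene-6-isopropoxy-4-methoxy-7-(methoxymethoxy)-5-(3-phenylpropanoyl)benzofuran-2(3H)-one | COc1c(C(=O)CCc2ccccc2)c(OC(C)C)c(OCOC)c2c1/C(=C/c1ccccc1)C(=O)O2 | intermediate
23 | cyclic chloroborate of the 6,7-diol (2-chloro-1,3,2-dioxaborole fused at C6–C7) | COc1c(C(=O)CCc2ccccc2)c3OB(Cl)Oc3c2c1/C(=C/c1ccccc1)C(=O)O2 | intermediate
24 | (Z)-3-benzylidene-6,7-dihydroxy-4-methoxy-5-(3-phenylpropanoyl)benzofuran-2(3H)-one | COc1c(C(=O)CCc2ccccc2)c(O)c(O)c2c1/C(=C/c1ccccc1)C(=O)O2 | target

Total step count: 9. Longest linear sequence: 9 steps (1 → 24).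

Steps most likely to fail

1. Step 4 (key step). The process at risk is thermal or trace-acid degradation of the ketene-acetal-like methoxyfuran unit, before or after ring expansion, together with air oxidation of the electron-rich phenol. The fallback sets out from 8 and comes back at 18; it introduces the C2 oxygen after the ring expansion instead of carrying it through. Dione 8 would be treated with 2-lithiofuran (furan, n-BuLi) and MOMCl as in step 3 to give (±)-4-(furan-2-yl)-3-isopropoxy-4-(methoxymethoxy)-2-[2-(2-phenylethyl)-1,3-dithian-2-yl]cyclobut-2-en-1-one F1, which has no ketene-acetal unit. The same thermolysis should give 6-isopropoxy-7-(methoxymethoxy)-5-[2-(2-phenylethyl)-1,3-dithian-2-yl]benzofuran-4-ol F2, and methylation as in step 5 should give 6-isopropoxy-4-methoxy-7-(methoxymethoxy)-5-[2-(2-phenylethyl)-1,3-dithian-2-yl]benzofuran F3. n-BuLi at −78 °C removes the only acidic ring proton to give the 2-lithiobenzofuran F4, which bis(trimethylsilyl) peroxide converts into the 2-(trimethylsilyloxy)benzofuran F5. Protodesilylation with dilute citric acid should then deliver lactone 18.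

2. Step 8. The process at risk is slow ionisation of the thioacetal carbon, which is wedged between two ortho alkoxy groups, so that hydrolysis stalls and prolonged contact with the mercury salt begins to erode the MOM ether or the alkene. The fallback sets out from 21 and comes back at 22; it unmasks the ketone in two stages through a sulfoxide. mCPBA (1 equiv, CH2Cl2, −78 °C) should oxidise one sulfur chemoselectively to the dithiane 1-oxide F6 (mixture of diastereomers). Its C–S bond is far more labile, and brief treatment with dilute aqueous acid in THF should hydrolyse it to ketone 22.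

3. Step 6. The process at risk is competitive cleavage of the MOM acetal by HCl, or incomplete demethylation of the oxocarbenium ion so that the ring opens on aqueous work-up. The fallback sets out from 16 and comes back at 18; it accepts ring opening and closes the lactone afterwards. Dilute aqueous acid in THF at 0 °C should hydrolyse 16 to methyl 2-{2-hydroxy-4-isopropoxy-6-methoxy-3-(methoxymethoxy)-5-[2-(2-phenylethyl)-1,3-dithian-2-yl]phenyl}acetate F7. Saponification with LiOH gives the corresponding hydroxy acid F8, and carbodiimide lactonisation (EDC·HCl, CH2Cl2) returns lactone 18.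

Further compounds
F1 | step 4 | (±)-4-(furan-2-yl)-3-isopropoxy-4-(methoxymethoxy)-2-[2-(2-phenylethyl)-1,3-dithian-2-yl]cyclobut-2-en-1-one | O=C1C(C2(CCc3ccccc3)SCCCS2)=C(OC(C)C)C1(OCOC)c1ccco1
F2 | step 4 | 6-isopropoxy-7-(methoxymethoxy)-5-[2-(2-phenylethyl)-1,3-dithian-2-yl]benzofuran-4-ol | Oc1c(C2(CCc3ccccc3)SCCCS2)c(OC(C)C)c(OCOC)c2occc12
F3 | step 4 | 6-isopropoxy-4-methoxy-7-(methoxymethoxy)-5-[2-(2-phenylethyl)-1,3-dithian-2-yl]benzofuran | COc1c(C2(CCc3ccccc3)SCCCS2)c(OC(C)C)c(OCOC)c2occc12
F4 | step 4 | 2-lithio-6-isopropoxy-4-methoxy-7-(methoxymethoxy)-5-[2-(2-phenylethyl)-1,3-dithian-2-yl]benzofuran | COc1c(C2(CCc3ccccc3)SCCCS2)c(OC(C)C)c(OCOC)c2oc([Li])cc12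
F5 | step 4 | 6-isopropoxy-4-methoxy-7-(methoxymethoxy)-5-[2-(2-phenylethyl)-1,3-dithian-2-yl]-2-(trimethylsilyloxy)benzofuran | COc1c(C2(CCc3ccccc3)SCCCS2)c(OC(C)C)c(OCOC)c2oc(O[Si](C)(C)C)cc12
F6 | step 8 | (Z)-3-benzylidene-6-isopropoxy-4-methoxy-7-(methoxymethoxy)-5-[1-oxido-2-(2-phenylethyl)-1,3-dithian-2-yl]benzofuran-2(3H)-one (mixture of sulfoxide diastereomers) | COc1c(C2(CCc3ccccc3)SCCCS2=O)c(OC(C)C)c(OCOC)c2c1/C(=C/c1ccccc1)C(=O)O2
F7 | step 6 | methyl 2-{2-hydroxy-4-isopropoxy-6-methoxy-3-(methoxymethoxy)-5-[2-(2-phenylethyl)-1,3-dithian-2-yl]phenyl}acetate | COC(=O)Cc1c(OC)c(C2(CCc3ccccc3)SCCCS2)c(OC(C)C)c(OCOC)c1O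
F8 | step 6 | 2-{2-hydroxy-4-isopropoxy-6-methoxy-3-(methoxymethoxy)-5-[2-(2-phenylethyl)-1,3-dithian-2-yl]phenyl}acetic acid | OC(=O)Cc1c(OC)c(C2(CCc3ccccc3)SCCCS2)c(OC(C)C)c(OCOC)c1O
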